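## Structural features

The target is a linear chain of eight benzene rings, lettered A to H from the 2,4,6-trihydroxyphenyl end to the 3,4,5-trihydroxyphenyl end. The rings are joined only by seven diaryl ether oxygens; there are 21 free phenolic hydroxyls, no stereocentre and no carbon–carbon bond between rings. Rings C, E and G are pentaoxygenated and share one pattern: two aryl ether oxygens on adjacent carbons, three contiguous hydroxyl-bearing carbons and a single C–H. Rings B and D are 2,6-dihydroxylated hydroquinone diethers. Ring F carries its ethers at C1 (to ring E) and C5 (to ring G) and hydroxyls at C3 and C4. The pyrogallol- and hydroxyquinol-type rings are oxidised by air, above all in base, so every hydroxyl stays a methyl ether until the last step; one benzyl ether and one silyl ether serve as handles. The real difficulty is the aryl–oxygen bonds at carbons flanked by oxygen substituents: B–O–C is tri-ortho-substituted, the C–O–D oxygen sits between two oxygens on ring C, and D–O–E is tetra-ortho-substituted. Such bonds resist copper coupling and nucleophilic aromatic substitution on electron-rich rings. The key step answers this at ring C (C1 to ring B, C2–H, C3 to C5 hydroxyl, C6 to ring D): an aryloxyacetylene supplies C1 and C2 and an aryloxycyclobutenone supplies C3 to C6, so bonds C1–C6 and C2–C3 form with both ether oxygens already sitting on non-aromatic carbons.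

## Logic of the disconnections

47 to 46: all 20 O–CH3 bonds are cut in one operation. Methyl ethers survive every earlier reagent (organolithium, hydride, heat, peracid, fluoride, base) and hide the air-sensitive polyphenol to the end. The forward step must cleave only sp3 C–O bonds, spare the seven diaryl ethers and be worked up without air.

46 to 44: the ring F C4–O bond is traced to a C–C bond to a formyl carbon. The formyl group is needed anyway to activate ring F for its two ether-forming substitutions; an aryl-migrating peracid oxidation turns it into the hydroxyl afterwards. The peracid must find the aldehyde before any electron-rich ring.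

44 to 43 and 40, then 43 to 35 and 41: the two aryl–oxygen bonds at ring F (C5–O to ring G, C1–O to ring E) are cut. Both ring F carbons carry at most one ortho substituent and lie ortho and para to the formyl group, so they are the easiest ethers in the molecule to make by addition–elimination. The octamer falls into a pentamer (35), a dimer (40) and a one-ring linchpin (41). The para position must react first, so the pentamer goes in first, released from its silyl ether by fluoride.

40 to 38 to 36 and 37: the ring G hydroxyl is again traced to a formyl group and the G–O–H bond is cut at the ring G carbon ortho to it. Both pieces are catalogue arenes. The forward coupling is at a doubly ortho-substituted bromide and relies on assistance by the neighbouring formyl group.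

35 to 34 to 32 to 29 and 31: the methyl and silyl groups on the two para oxygens of ring E are removed, ring E is taken to the quinone level, and the D–O–E bond is cut at the bromine-bearing quinone carbon. This is the tetra-ortho-substituted ether; a quinone carbon accepts a hindered phenoxide where an arene would not, and the two quinone oxygens return as the ring E oxygens at C2 and C5. Substitution at C–Br must outrun electron transfer and addition at C–H, and the two hydroxyls of 33 must be told apart by their ortho substitution. 31 comes from 30 by cutting the C–Br bond.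

29 to 28 to 27: the ring D C4 oxygen is traced to its benzyl ether and one ring C methyl ether to the free phenol. Benzyl is the one group removable by hydrogenolysis beside twelve methyl ethers, so the ring D oxygen can be exposed alone.

27 to 12 and 22: ring C is cut at C1–C6 (between the two ether carbons) and at C2–C3 (between the C–H carbon and a hydroxyl carbon). A tetramer becomes a two-ring alkyne and a four-membered ring carrying ring D, and neither hindered ether of ring C has to be made on an arene. The forward step needs one orientation of the (2+2) addition, and it needs the aryloxy group of 22 on the carbon next to the carbonyl.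

12 to 9 to 7 and 8: the two alkyne carbons (ring C C1 and C2) are traced to 8 and the O–C(sp) bond to the phenol oxygen of 7. The terminal ynol ether must be made cold and used at once.

7 to 5 to 3 and 4, and 3 to 1: both hydroxyls are traced to formyl groups, and the A–O–B bond is cut at ring B C1, an unhindered carbon para to the formyl group. Ring A enters as the hindered phenol nucleophile, so the coupling catalyst must tolerate a 2,6-disubstituted phenoxide.

22 to 21 to 20 to 18 and 16 (through 19), 18 to 17, and 16 to 14 to 13: the methyl group on the C4 oxygen and the C4 hydrogen are removed, which leads to a mixed aryl methyl squarate. Its aryl–oxygen bond is cut at a chlorine-bearing carbon rather than at an alkoxy-bearing one, because exchange of an alkoxy for an aryloxy group on a squarate is uphill while chloride displacement is irreversible. The hydride must choose the carbonyl conjugated with the aryloxy oxygen. Ring D is bought with its full oxygen pattern in 13.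

## Other disconnections considered

Alternative 1: The cut is at ring F. Both its aryl–oxygen bonds are broken (C1 to the ring E oxygen, C5 to the ring G oxygen), giving the pentamer phenoxide 42, the dimer phenol 40 and the linchpin 2,4,6-trifluorobenzaldehyde A1. The forward key step would be a one-pot double nucleophilic aromatic substitution: 42 at the fluorine para to the formyl group, then 40 at an ortho fluorine, giving the complete chain as fluoro aldehyde A2.
- In its favour: maximal convergence in the last skeletal bonds, a cheap linchpin, a simple addition–elimination mechanism, unhindered ring F carbons, and a formyl group that is the latent C4 hydroxyl.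
- Against it here: three fluorines must be told apart by rate alone (para before ortho, mono before bis). The third fluorine of A2 must still be exchanged for oxygen on the full-size aldehyde. Above all it presupposes 42 and offers nothing for the hindered ethers of rings C and E.
- Comparison: in mechanism it is the simpler and better-precedented bond construction, and at ring F it is the equal of the chosen plan, which closes the same two ethers by the same logic in steps 21 and 22. The chosen plan uses 41, whose methoxy group saves the late fluorine exchange. As the step carrying the strategy it is weaker, because it leaves the tri- and tetra-ortho-substituted ethers unsolved.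

Alternative 2: The cut is inside ring D. The two carbon–carbon bonds from its C–H carbons are broken, one to the methoxy-bearing carbon and one to an ester-bearing carbon that must later become the second oxygen-bearing carbon. Ring D would come from the diene A3 (1,4-dimethoxy-1,3-bis(trimethylsilyloxy)buta-1,3-diene) and the 2-aryloxymalonaldehyde A4, which carries the A–B–C aryloxy group. The forward key step would be a TiCl4-mediated formal (3+3) cyclocondensation of Mukaiyama aldol type, giving salicylate A5 with the ring D C4 hydroxyl free between methoxy and ester.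
- In its favour: the oxygen that must make the tetra-ortho ether to ring E arrives free and unambiguous without a protecting group. The C–O–D oxygen comes in on an sp3 carbon. The symmetry of A4 removes any regiochemical question.
- Against it here: ring D is the one ring whose oxygen pattern can be bought (13), so a ring synthesis is spent where none is needed. The ester must be degraded to a hydroxyl (reduction to the aldehyde level, aryl-migrating oxidation, methylation). A4 is an enolised dialdehyde prone to self-condensation, and TiCl4 is a strong Lewis acid towards ten methyl ethers. A4 still contains the tri-ortho B–O–C ether, for which this plan has no construction.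
- Comparison: structurally it is the better plan on one point, since it gives the hindered ring D phenol directly where the chosen plan needs steps 6 and 14. Mechanistically an ionic aldol–cyclisation is no less reliable than a thermal pericyclic cascade. In step economy it loses through the ester degradation, and it solves an easier ring than ring C.

Alternative 3: The cut is in ring G, at the bond between the carbon that will carry the ring F oxygen (C1) and the lone C–H carbon (C2). Ring G is traced to the racemic cyclobutenone A6, 3,4-dimethoxy-4-(1-methoxyethenyl)-2-(3,4,5-trimethoxyphenoxy)cyclobut-2-en-1-one, made from a mixed aryl methyl squarate by 1,2-addition of a lithiated enol ether and O-methylation. The forward key step would be thermal 4π opening of A6 to a dienylketene, 6π electrocyclisation joining the ketene carbon to the vinyl CH2, and enolisation to phenol A7, which is identical with 40.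
- In its favour: it shares the idea of the chosen key step (the aryl ether oxygen is set on a four-membered ring carbon, not on an arene) but is unimolecular, so no ketene has to be intercepted. The free hydroxyl appears only where ring F must attach.
- Against it here: 40 is reachable in two steps from catalogue arenes (steps 19 and 20), so about four steps of squarate chemistry are poor value. The addition carries the same regiochemical demand as step 10. Rings C and E are left untouched, and transferred to ring C it would deliver a free outer hydroxyl, so the B–O–C ether would again have to be made on an arene.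
- Comparison: in structural logic it is the equal of the chosen plan, and in mechanism it is the better of the two because it is unimolecular. In step economy for this fragment and in strategic reach it is weaker, because only the intermolecular benzannulation brings ring B in on the alkyne.

Key step: step 12

Assumption: 4, 30, 36, 37 and 41 are taken as purchasable building blocks.

Remark: each fragment structure was checked ring by ring against the target and none needed correction. Ring C requires the aryloxy group of 22 on C2 (next to the carbonyl) and methoxy on C3, which is the isomer used. Compared with an ester-exchange route, the mixed squarate is made through the chloride, and the terminal ynol ether is never stored.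

Abbreviation: ABCD–O– is the 4-{6-[2,6-dimethoxy-4-(2,4,6-trimethoxyphenoxy)phenoxy]-2,3,4-trimethoxyphenoxy}-2,6-dimethoxyphenoxy group, that is 29 without its hydroxyl hydrogen.

## Route

Step 1
Reactants: 1 2,4,6-trimethoxybenzaldehyde
Product: 3 2,4,6-trimethoxyphenol, via aryl formate 2 (not isolated)
Conditions: mCPBA, CH2Cl2, 0 °C to rt; then K2CO3 (cat.), MeOH, rt
Reagents that add atoms: 3-chloroperbenzoic acid O=C(OO)c1cccc(Cl)c1
Why: Baeyer–Villiger oxidation of an electron-rich benzaldehyde; the trimethoxyphenyl group migrates in the peracid adduct and mild methanolysis of the formate should give the phenol.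

Step 2
Reactants: 3 2,4,6-trimethoxyphenol; 4 4-bromo-2,6-dimethoxybenzaldehyde
Product: 5 2,6-dimethoxy-4-(2,4,6-trimethoxyphenoxy)benzaldehyde
Conditions: CuI (10 mol%), picolinic acid (20 mol%), K3PO4, DMSO, 90 °C, argon
Reagents that add atoms: none
Why: Ullmann-type diaryl ether synthesis; the bromide is unhindered and activated by the para formyl group, and picolinic acid-ligated copper is a known system for 2,6-disubstituted phenols. The aldehyde has no α-hydrogen and should tolerate K3PO4.

Step 3
Reactants: 5 2,6-dimethoxy-4-(2,4,6-trimethoxyphenoxy)benzaldehyde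
Product: 7 2,6-dimethoxy-4-(2,4,6-trimethoxyphenoxy)phenol, via aryl formate 6 (not isolated)
Conditions: mCPBA (1.1 equiv), CH2Cl2, 0 °C; then K2CO3 (cat.), MeOH, rt
Reagents that add atoms: 3-chloroperbenzoic acid O=C(OO)c1cccc(Cl)c1
Why: Baeyer–Villiger oxidation; aryl migration is favoured by two ortho methoxy groups and the para aryloxy group. One equivalent of peracid at 0 °C should leave electron-rich ring A alone.

Step 4
Reactants: 7 2,6-dimethoxy-4-(2,4,6-trimethoxyphenoxy)phenol; 8 trichloroethylene
Product: 9 2-{[(E)-1,2-dichloroethenyl]oxy}-1,3-dimethoxy-5-(2,4,6-trimethoxyphenoxy)benzene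
Conditions: K2CO3, DMF, 70 °C, closed vessel
Reagents that add atoms: none
Why: Known dichlorovinyl ether synthesis from phenols: base converts 8 into dichloroacetylene, which stays dilute and transient, and anti addition of the phenoxide should give the (E)-ether. Carbonate replaces the metal hydride often used for this step.

Step 5
Reactants: 9 2-{[(E)-1,2-dichloroethenyl]oxy}-1,3-dimethoxy-5-(2,4,6-trimethoxyphenoxy)benzene
Product: 12 2-(ethynyloxy)-1,3-dimethoxy-5-(2,4,6-trimethoxyphenoxy)benzene, via chloroalkynyl ether 10 (not isolated), via lithium acetylide 11 (not isolated)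
Conditions: n-BuLi (2.2 equiv), THF, –78 to –40 °C; MeOH, –78 °C
Reagents that add atoms: none
Why: Known conversion of dichlorovinyl ethers into ynol ethers: elimination of HCl gives the chloroalkyne, chlorine–lithium exchange gives the acetylide, and cold protonation should give the terminal ynol ether. It is kept cold in solution and used at once.

Step 6
Reactants: 13 syringaldehyde
Product: 14 4-(benzyloxy)-3,5-dimethoxybenzaldehyde
Conditions: BnBr, K2CO3, DMF, rt
Reagents that add atoms: benzyl bromide BrCc1ccccc1
Why: Williamson etherification; benzyl marks the ring D C4 oxygen as the only one later freed by hydrogenolysis.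

Step 7
Reactants: 14 4-(benzyloxy)-3,5-dimethoxybenzaldehyde
Product: 16 4-(benzyloxy)-3,5-dimethoxyphenol, via aryl formate 15 (not isolated)
Conditions: mCPBA, CH2Cl2, 0 °C to rt; then K2CO3 (cat.), MeOH, rt
Reagents that add atoms: 3-chloroperbenzoic acid O=C(OO)c1cccc(Cl)c1
Why: Baeyer–Villiger oxidation and formate methanolysis, as in step 1; the trialkoxyphenyl group migrates.

Step 8
Reactants: 17 squaric acid
Product: 18 3,4-dichlorocyclobut-3-ene-1,2-dione
Conditions: (COCl)2, DMF (cat.), CH2Cl2, reflux
Reagents that add atoms: oxalyl chloride O=C(Cl)C(Cl)=O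
Why: Standard Vilsmeier-type conversion of the vinylogous diacid into its dichloride.

Step 9
Reactants: 18 3,4-dichlorocyclobut-3-ene-1,2-dione; 16 4-(benzyloxy)-3,5-dimethoxyphenol
Product: 20 3-[4-(benzyloxy)-3,5-dimethoxyphenoxy]-4-methoxycyclobut-3-ene-1,2-dione, via chloro ester 19 (not isolated)
Conditions: MeOH (1.0 equiv), i-Pr2NEt, CH2Cl2, –78 °C; then 16, i-Pr2NEt, –78 to 0 °C
Reagents that add atoms: methanol CO
Why: Two successive vinylogous acyl substitutions (addition–elimination): methanol replaces the first chloride and the phenol the remaining, less reactive one. Chloride loss is irreversible, whereas aryloxy-for-alkoxy exchange on a dialkyl squarate would be uphill, and no free methanol remains to cleave the activated aryl ester.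

Step 10
Reactants: 20 3-[4-(benzyloxy)-3,5-dimethoxyphenoxy]-4-methoxycyclobut-3-ene-1,2-dione
Product: 21 racemic 2-[4-(benzyloxy)-3,5-dimethoxyphenoxy]-4-hydroxy-3-methoxycyclobut-2-en-1-one
Conditions: LiAlH(OtBu)3, THF, –78 °C; then pH 7 buffer
Reagents that add atoms: none
Why: 1,2-Reduction of a squarate ester by a bulky alkoxyaluminium hydride, known for dialkyl squarates. The carbonyl conjugated through the ring double bond with the weaker donor (aryloxy) is the less stabilised vinylogous ester and should take the hydride, so the surviving carbonyl sits next to the aryloxy carbon. The new stereocentre is racemic and disappears in step 12.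

Step 11
Reactants: 21 racemic 2-[4-(benzyloxy)-3,5-dimethoxyphenoxy]-4-hydroxy-3-methoxycyclobut-2-en-1-one
Product: 22 racemic 2-[4-(benzyloxy)-3,5-dimethoxyphenoxy]-3,4-dimethoxycyclobut-2-en-1-one
Conditions: MeI, Ag2O, MeCN, rt, dark
Reagents that add atoms: iodomethane CI
Why: Silver oxide-mediated O-methylation under non-acidic, weakly basic conditions, chosen because 4-hydroxycyclobutenones ionise with acid and open with strong base. As a methyl ether this oxygen ends as an ordinary ring C methoxy.

Step 12
Reactants: 12 2-(ethynyloxy)-1,3-dimethoxy-5-(2,4,6-trimethoxyphenoxy)benzene; 22 racemic 2-[4-(benzyloxy)-3,5-dimethoxyphenoxy]-3,4-dimethoxycyclobut-2-en-1-one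
Product: 27 4-[4-(benzyloxy)-3,5-dimethoxyphenoxy]-5-[2,6-dimethoxy-4-(2,4,6-trimethoxyphenoxy)phenoxy]-2,3-dimethoxyphenol, via vinylketene 23 (not isolated), via vinylcyclobutenone 24 (not isolated), via dienylketene 25 (not isolated), via cyclohexadienone 26 (not isolated)
Conditions: toluene (0.5 M), 80 then 110 °C, argon, 22 in slight excess; then K2CO3, MeOH, rt
Reagents that add atoms: none
Why: Danheiser benzannulation, the known reaction of cyclobutenones with alkoxyacetylenes to give resorcinol monoethers, applied here with an aryloxy group on each partner. Thermal conrotatory 4π opening of 22, with the C4 methoxy group turning outward, gives vinylketene 23. The terminal carbon of 12, made nucleophilic by the ether oxygen, attacks the ketene carbonyl carbon and the (2+2) addition closes to 24, which forms ring C bonds C2–C3 and C1–C6. A second 4π opening (aryloxy outward, dienyl arm inward) gives dienylketene 25, whose thermal disrotatory 6π electrocyclisation closes ring C as cyclohexadienone 26, and enolisation should give phenol 27. The only selectivity needed is the orientation of the (2+2) addition; the polarisation of the ynol ether secures it and places the ring B ether next to the ring D ether and meta to the new hydroxyl. No stereocentre remains, since the sp3 centres of 24 and 26 are lost on ring opening and enolisation. The closing methanolysis only cleaves any aryl ester formed from 27 and 23.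

Step 13
Reactants: 27 4-[4-(benzyloxy)-3,5-dimethoxyphenoxy]-5-[2,6-dimethoxy-4-(2,4,6-trimethoxyphenoxy)phenoxy]-2,3-dimethoxyphenol
Product: 28 2-(benzyloxy)-1,3-dimethoxy-5-{6-[2,6-dimethoxy-4-(2,4,6-trimethoxyphenoxy)phenoxy]-2,3,4-trimethoxyphenoxy}benzene
Conditions: MeI, K2CO3, acetone, reflux
Reagents that add atoms: iodomethane CI
Why: Williamson methylation of the only free phenol.

Step 14
Reactants: 28 2-(benzyloxy)-1,3-dimethoxy-5-{6-[2,6-dimethoxy-4-(2,4,6-trimethoxyphenoxy)phenoxy]-2,3,4-trimethoxyphenoxy}benzene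
Product: 29 4-{6-[2,6-dimethoxy-4-(2,4,6-trimethoxyphenoxy)phenoxy]-2,3,4-trimethoxyphenoxy}-2,6-dimethoxyphenol
Conditions: H2 (1 atm), 10% Pd/C, EtOAc–MeOH, rt
Reagents that add atoms: none
Why: Hydrogenolysis of the benzyl ether; methyl and diaryl ethers are inert, so only the ring D C4 hydroxyl should be freed.

Step 15
Reactants: 30 2,6-dimethoxy-1,4-benzoquinone
Product: 31 2-bromo-3,5-dimethoxy-1,4-benzoquinone
Conditions: Br2 (1.0 equiv), CH2Cl2, 0 °C; then Et3N
Reagents that add atoms: bromine BrBr
Why: Electrophilic bromination by addition and dehydrobromination at the α-carbon of the vinylogous ester, the only nucleophilic C–H site. One equivalent limits dibromination.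

Step 16
Reactants: 29 4-{6-[2,6-dimethoxy-4-(2,4,6-trimethoxyphenoxy)phenoxy]-2,3,4-trimethoxyphenoxy}-2,6-dimethoxyphenol; 31 2-bromo-3,5-dimethoxy-1,4-benzoquinone
Product: 32 2-(ABCD–O)-3,5-dimethoxycyclohexa-2,5-diene-1,4-dione
Conditions: K2CO3, MeCN, 0 °C to rt, argon
Reagents that add atoms: none
Why: Addition–elimination on a halobenzoquinone: the phenoxide adds at C–Br, β to the cross-conjugated and more electrophilic carbonyl, and bromide leaves irreversibly, while addition at the methoxy carbons is reversible and uphill. The carbon attacked is not aromatic, so the tetra-ortho-substituted ether should form without a metal.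

Step 17
Reactants: 32 2-(ABCD–O)-3,5-dimethoxycyclohexa-2,5-diene-1,4-dione
Product: 34 3-(ABCD–O)-2,6-dimethoxy-4-[(triisopropylsilyl)oxy]phenol, via hydroquinone 33 (not isolated)
Conditions: Na2S2O4, EtOAc–H2O, rt; then TIPSCl (1.05 equiv), imidazole, DMF, 0 °C
Reagents that add atoms: triisopropylsilyl chloride CC(C)[Si](Cl)(C(C)C)C(C)C
Why: Dithionite reduction of the quinone, then sterically controlled silylation. The bulky silyl chloride should take the hydroxyl with one ortho substituent and leave the one between two methoxy groups, which tells the two ring E oxygens apart.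

Step 18
Reactants: 34 3-(ABCD–O)-2,6-dimethoxy-4-[(triisopropylsilyl)oxy]phenol
Product: 35 [2-(ABCD–O)-3,4,5-trimethoxyphenoxy]triisopropylsilane
Conditions: MeI, K2CO3, acetone, reflux
Reagents that add atoms: iodomethane CI
Why: Williamson methylation of the hindered phenol; a triisopropylsilyl aryl ether should survive carbonate in acetone.

Step 19
Reactants: 36 3,4,5-trimethoxyphenol; 37 2-bromo-3,4,5-trimethoxybenzaldehyde
Product: 38 3,4,5-trimethoxy-2-(3,4,5-trimethoxyphenoxy)benzaldehyde
Conditions: CuI (10 mol%), picolinic acid (20 mol%), K3PO4, DMSO, 90 °C, argon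
Reagents that add atoms: none
Why: Ullmann-type coupling assisted by the ortho formyl group, the known ortho effect of 2-bromobenzaldehydes; the phenol partner is unhindered.

Step 20
Reactants: 38 3,4,5-trimethoxy-2-(3,4,5-trimethoxyphenoxy)benzaldehyde
Product: 40 3,4,5-trimethoxy-2-(3,4,5-trimethoxyphenoxy)phenol, via aryl formate 39 (not isolated)
Conditions: mCPBA, CH2Cl2, 0 °C to rt; then K2CO3 (cat.), MeOH, rt
Reagents that add atoms: 3-chloroperbenzoic acid O=C(OO)c1cccc(Cl)c1
Why: Baeyer–Villiger oxidation and methanolysis; the hydroxyl appears only at the carbon that held the formyl group, so no two oxygens need to be told apart.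

Step 21
Reactants: 35 [2-(ABCD–O)-3,4,5-trimethoxyphenoxy]triisopropylsilane; 41 2,4-difluoro-6-methoxybenzaldehyde
Product: 43 2-fluoro-6-methoxy-4-[2-(ABCD–O)-3,4,5-trimethoxyphenoxy]benzaldehyde, via caesium phenoxide 42 (not isolated)
Conditions: CsF, DMF, rt to 40 °C
Reagents that add atoms: none
Why: Fluoride cleaves the silyl ether and the released phenoxide substitutes the fluorine para to the formyl group (nucleophilic aromatic substitution). Para attack is favoured for a bulky, non-chelated phenoxide in DMF. The methoxy group of 41 already holds the third ring F oxygen.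

Step 22
Reactants: 43 2-fluoro-6-methoxy-4-[2-(ABCD–O)-3,4,5-trimethoxyphenoxy]benzaldehyde; 40 3,4,5-trimethoxy-2-(3,4,5-trimethoxyphenoxy)phenol
Product: 44 2-methoxy-4-[2-(ABCD–O)-3,4,5-trimethoxyphenoxy]-6-[3,4,5-trimethoxy-2-(3,4,5-trimethoxyphenoxy)phenoxy]benzaldehyde
Conditions: Cs2CO3, DMSO, 80 °C, argon
Reagents that add atoms: none
Why: Nucleophilic aromatic substitution of the remaining fluorine, ortho to the formyl group; the aryloxy group set in step 21 is meta to this carbon and does not deactivate it by resonance.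

Step 23
Reactants: 44 2-methoxy-4-[2-(ABCD–O)-3,4,5-trimethoxyphenoxy]-6-[3,4,5-trimethoxy-2-(3,4,5-trimethoxyphenoxy)phenoxy]benzaldehyde
Product: 46 2-methoxy-4-[2-(ABCD–O)-3,4,5-trimethoxyphenoxy]-6-[3,4,5-trimethoxy-2-(3,4,5-trimethoxyphenoxy)phenoxy]phenol, via aryl formate 45 (not isolated)
Conditions: mCPBA (1.1 equiv), CH2Cl2, 0 °C; then K2CO3 (cat.), MeOH, rt
Reagents that add atoms: 3-chloroperbenzoic acid O=C(OO)c1cccc(Cl)c1
Why: Baeyer–Villiger oxidation; the 2,4,6-trioxygenated ring F migrates readily, and low temperature with one equivalent of peracid should prevent hydroxylation of the other rings.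

Step 24
Reactants: 46 2-methoxy-4-[2-(ABCD–O)-3,4,5-trimethoxyphenoxy]-6-[3,4,5-trimethoxy-2-(3,4,5-trimethoxyphenoxy)phenoxy]phenol
Product: 47 CNP0309601.0 (46 with each of its 20 methoxy groups replaced by hydroxyl)
Conditions: BBr3 (excess), CH2Cl2, –78 °C to rt; MeOH then degassed H2O, argon
Reagents that add atoms: none
Why: Lewis acid cleavage of aryl methyl ethers: bromide attacks the methyl carbon of each boron–ether complex. Diaryl ethers offer no sp3 carbon and should survive; degassed work-up protects the polyphenol.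

## Compound list

1 | 2,4,6-trimethoxybenzaldehyde | COc1cc(OC)c(C=O)c(OC)c1 | starting material
2 | 2,4,6-trimethoxyphenyl formate | COc1cc(OC)c(OC=O)c(OC)c1 | intermediate (not isolated)
3 | 2,4,6-trimethoxyphenol | COc1cc(OC)c(O)c(OC)c1 | intermediate
4 | 4-bromo-2,6-dimethoxybenzaldehyde | COc1cc(Br)cc(OC)c1C=O | starting material
5 | 2,6-dimethoxy-4-(2,4,6-trimethoxyphenoxy)benzaldehyde | O=Cc1c(OC)cc(Oc2c(OC)cc(OC)cc2OC)cc1OC | intermediate
6 | 2,6-dimethoxy-4-(2,4,6-trimethoxyphenoxy)phenyl formate | O=COc1c(OC)cc(Oc2c(OC)cc(OC)cc2OC)cc1OC | intermediate (not isolated)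
7 | 2,6-dimethoxy-4-(2,4,6-trimethoxyphenoxy)phenol | Oc1c(OC)cc(Oc2c(OC)cc(OC)cc2OC)cc1OC | intermediate
8 | trichloroethylene | ClC=C(Cl)Cl | starting material
9 | 2-{[(E)-1,2-dichloroethenyl]oxy}-1,3-dimethoxy-5-(2,4,6-trimethoxyphenoxy)benzene | Cl/C=C(/Cl)Oc1c(OC)cc(Oc2c(OC)cc(OC)cc2OC)cc1OC | intermediate
10 | 2-[(chloroethynyl)oxy]-1,3-dimethoxy-5-(2,4,6-trimethoxyphenoxy)benzene | ClC#COc1c(OC)cc(Oc2c(OC)cc(OC)cc2OC)cc1OC | intermediate (not isolated)
11 | lithium [2,6-dimethoxy-4-(2,4,6-trimethoxyphenoxy)phenoxy]ethynide | [Li]C#COc1c(OC)cc(Oc2c(OC)cc(OC)cc2OC)cc1OC | intermediate (not isolated)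
12 | 2-(ethynyloxy)-1,3-dimethoxy-5-(2,4,6-trimethoxyphenoxy)benzene | C#COc1c(OC)cc(Oc2c(OC)cc(OC)cc2OC)cc1OC | intermediate
13 | syringaldehyde (4-hydroxy-3,5-dimethoxybenzaldehyde) | COc1cc(C=O)cc(OC)c1O | starting material
14 | 4-(benzyloxy)-3,5-dimethoxybenzaldehyde | COc1cc(C=O)cc(OC)c1OCc1ccccc1 | intermediate
15 | 4-(benzyloxy)-3,5-dimethoxyphenyl formate | O=COc1cc(OC)c(OCc2ccccc2)c(OC)c1 | intermediate (not isolated)
16 | 4-(benzyloxy)-3,5-dimethoxyphenol | Oc1cc(OC)c(OCc2ccccc2)c(OC)c1 | intermediate
17 | squaric acid (3,4-dihydroxycyclobut-3-ene-1,2-dione) | O=C1C(O)=C(O)C1=O | starting material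
18 | 3,4-dichlorocyclobut-3-ene-1,2-dione | O=C1C(Cl)=C(Cl)C1=O | intermediate
19 | 3-chloro-4-methoxycyclobut-3-ene-1,2-dione | COC1=C(Cl)C(=O)C1=O | intermediate (not isolated)
20 | 3-[4-(benzyloxy)-3,5-dimethoxyphenoxy]-4-methoxycyclobut-3-ene-1,2-dione | COC1=C(Oc2cc(OC)c(OCc3ccccc3)c(OC)c2)C(=O)C1=O | intermediate
21 | racemic 2-[4-(benzyloxy)-3,5-dimethoxyphenoxy]-4-hydroxy-3-methoxycyclobut-2-en-1-one | O=C1C(Oc2cc(OC)c(OCc3ccccc3)c(OC)c2)=C(OC)C1O | intermediate
22 | racemic 2-[4-(benzyloxy)-3,5-dimethoxyphenoxy]-3,4-dimethoxycyclobut-2-en-1-one | O=C1C(Oc2cc(OC)c(OCc3ccccc3)c(OC)c2)=C(OC)C1OC | intermediate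
23 | (3Z)-2-[4-(benzyloxy)-3,5-dimethoxyphenoxy]-3,4-dimethoxybuta-1,3-dien-1-one (vinylketene) | O=C=C(Oc1cc(OC)c(OCc2ccccc2)c(OC)c1)/C(OC)=C/OC | intermediate (not isolated)
24 | racemic 4-[4-(benzyloxy)-3,5-dimethoxyphenoxy]-4-[(Z)-1,2-dimethoxyethenyl]-3-[2,6-dimethoxy-4-(2,4,6-trimethoxyphenoxy)phenoxy]cyclobut-2-en-1-one | O=C1C=C(Oc2c(OC)cc(Oc3c(OC)cc(OC)cc3OC)cc2OC)C1(Oc1cc(OC)c(OCc2ccccc2)c(OC)c1)/C(OC)=C/OC | intermediate (not isolated)
25 | (3Z,5Z)-4-[4-(benzyloxy)-3,5-dimethoxyphenoxy]-3-[2,6-dimethoxy-4-(2,4,6-trimethoxyphenoxy)phenoxy]-5,6-dimethoxyhexa-1,3,5-trien-1-one (dienylketene) | O=C=C/C(Oc1c(OC)cc(Oc2c(OC)cc(OC)cc2OC)cc1OC)=C(Oc1cc(OC)c(OCc2ccccc2)c(OC)c1)\C(OC)=C\OC | intermediate (not isolated)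
26 | racemic 4-[4-(benzyloxy)-3,5-dimethoxyphenoxy]-3-[2,6-dimethoxy-4-(2,4,6-trimethoxyphenoxy)phenoxy]-5,6-dimethoxycyclohexa-2,4-dien-1-one | O=C1C=C(Oc2c(OC)cc(Oc3c(OC)cc(OC)cc3OC)cc2OC)C(Oc2cc(OC)c(OCc3ccccc3)c(OC)c2)=C(OC)C1OC | intermediate (not isolated)
27 | 4-[4-(benzyloxy)-3,5-dimethoxyphenoxy]-5-[2,6-dimethoxy-4-(2,4,6-trimethoxyphenoxy)phenoxy]-2,3-dimethoxyphenol | Oc1cc(Oc2c(OC)cc(Oc3c(OC)cc(OC)cc3OC)cc2OC)c(Oc2cc(OC)c(OCc3ccccc3)c(OC)c2)c(OC)c1OC | intermediate
28 | 2-(benzyloxy)-1,3-dimethoxy-5-{6-[2,6-dimethoxy-4-(2,4,6-trimethoxyphenoxy)phenoxy]-2,3,4-trimethoxyphenoxy}benzene | COc1cc(Oc2c(OC)cc(Oc3c(OC)cc(OC)cc3OC)cc2OC)c(Oc2cc(OC)c(OCc3ccccc3)c(OC)c2)c(OC)c1OC | intermediate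
29 | 4-{6-[2,6-dimethoxy-4-(2,4,6-trimethoxyphenoxy)phenoxy]-2,3,4-trimethoxyphenoxy}-2,6-dimethoxyphenol | Oc1c(OC)cc(Oc2c(Oc3c(OC)cc(Oc4c(OC)cc(OC)cc4OC)cc3OC)cc(OC)c(OC)c2OC)cc1OC | intermediate
30 | 2,6-dimethoxy-1,4-benzoquinone | COC1=CC(=O)C=C(OC)C1=O | starting material
31 | 2-bromo-3,5-dimethoxy-1,4-benzoquinone | O=C1C=C(OC)C(=O)C(OC)=C1Br | intermediate
32 | 2-(ABCD–O)-3,5-dimethoxycyclohexa-2,5-diene-1,4-dione | O=C1C=C(OC)C(=O)C(OC)=C1Oc1c(OC)cc(Oc2c(Oc3c(OC)cc(Oc4c(OC)cc(OC)cc4OC)cc3OC)cc(OC)c(OC)c2OC)cc1OC | intermediate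
33 | 2-(ABCD–O)-3,5-dimethoxybenzene-1,4-diol | Oc1cc(OC)c(O)c(OC)c1Oc1c(OC)cc(Oc2c(Oc3c(OC)cc(Oc4c(OC)cc(OC)cc4OC)cc3OC)cc(OC)c(OC)c2OC)cc1OC | intermediate (not isolated)
34 | 3-(ABCD–O)-2,6-dimethoxy-4-[(triisopropylsilyl)oxy]phenol | CC(C)[Si](C(C)C)(C(C)C)Oc1cc(OC)c(O)c(OC)c1Oc1c(OC)cc(Oc2c(Oc3c(OC)cc(Oc4c(OC)cc(OC)cc4OC)cc3OC)cc(OC)c(OC)c2OC)cc1OC | intermediate
35 | [2-(ABCD–O)-3,4,5-trimethoxyphenoxy]triisopropylsilane | CC(C)[Si](C(C)C)(C(C)C)Oc1cc(OC)c(OC)c(OC)c1Oc1c(OC)cc(Oc2c(Oc3c(OC)cc(Oc4c(OC)cc(OC)cc4OC)cc3OC)cc(OC)c(OC)c2OC)cc1OC | intermediate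
36 | 3,4,5-trimethoxyphenol | COc1cc(O)cc(OC)c1OC | starting material
37 | 2-bromo-3,4,5-trimethoxybenzaldehyde | COc1cc(C=O)c(Br)c(OC)c1OC | starting material
38 | 3,4,5-trimethoxy-2-(3,4,5-trimethoxyphenoxy)benzaldehyde | COc1cc(C=O)c(Oc2cc(OC)c(OC)c(OC)c2)c(OC)c1OC | intermediate
39 | 3,4,5-trimethoxy-2-(3,4,5-trimethoxyphenoxy)phenyl formate | O=COc1cc(OC)c(OC)c(OC)c1Oc1cc(OC)c(OC)c(OC)c1 | intermediate (not isolated)
40 | 3,4,5-trimethoxy-2-(3,4,5-trimethoxyphenoxy)phenol | Oc1cc(OC)c(OC)c(OC)c1Oc1cc(OC)c(OC)c(OC)c1 | intermediate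
41 | 2,4-difluoro-6-methoxybenzaldehyde | COc1cc(F)cc(F)c1C=O | starting material
42 | caesium 2-(ABCD–O)-3,4,5-trimethoxyphenoxide | [Cs+].[O-]c1cc(OC)c(OC)c(OC)c1Oc1c(OC)cc(Oc2c(Oc3c(OC)cc(Oc4c(OC)cc(OC)cc4OC)cc3OC)cc(OC)c(OC)c2OC)cc1OC | intermediate (not isolated)
43 | 2-fluoro-6-methoxy-4-[2-(ABCD–O)-3,4,5-trimethoxyphenoxy]benzaldehyde | O=Cc1c(F)cc(Oc2cc(OC)c(OC)c(OC)c2Oc2c(OC)cc(Oc3c(Oc4c(OC)cc(Oc5c(OC)cc(OC)cc5OC)cc4OC)cc(OC)c(OC)c3OC)cc2OC)cc1OC | intermediate
44 | 2-methoxy-4-[2-(ABCD–O)-3,4,5-trimethoxyphenoxy]-6-[3,4,5-trimethoxy-2-(3,4,5-trimethoxyphenoxy)phenoxy]benzaldehyde | O=Cc1c(OC)cc(Oc2cc(OC)c(OC)c(OC)c2Oc2c(OC)cc(Oc3c(Oc4c(OC)cc(Oc5c(OC)cc(OC)cc5OC)cc4OC)cc(OC)c(OC)c3OC)cc2OC)cc1Oc1cc(OC)c(OC)c(OC)c1Oc1cc(OC)c(OC)c(OC)c1 | intermediate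
45 | 2-methoxy-4-[2-(ABCD–O)-3,4,5-trimethoxyphenoxy]-6-[3,4,5-trimethoxy-2-(3,4,5-trimethoxyphenoxy)phenoxy]phenyl formate | O=COc1c(OC)cc(Oc2cc(OC)c(OC)c(OC)c2Oc2c(OC)cc(Oc3c(Oc4c(OC)cc(Oc5c(OC)cc(OC)cc5OC)cc4OC)cc(OC)c(OC)c3OC)cc2OC)cc1Oc1cc(OC)c(OC)c(OC)c1Oc1cc(OC)c(OC)c(OC)c1 | intermediate (not isolated)
46 | 2-methoxy-4-[2-(ABCD–O)-3,4,5-trimethoxyphenoxy]-6-[3,4,5-trimethoxy-2-(3,4,5-trimethoxyphenoxy)phenoxy]phenol | Oc1c(OC)cc(Oc2cc(OC)c(OC)c(OC)c2Oc2c(OC)cc(Oc3c(Oc4c(OC)cc(Oc5c(OC)cc(OC)cc5OC)cc4OC)cc(OC)c(OC)c3OC)cc2OC)cc1Oc1cc(OC)c(OC)c(OC)c1Oc1cc(OC)c(OC)c(OC)c1 | intermediate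
47 | CNP0309601.0 (46 with all 20 methoxy groups as hydroxyl; eight rings A to H, 21 hydroxyls, no stereocentre) | Oc1cc(O)c(Oc2cc(O)c(Oc3cc(O)c(O)c(O)c3Oc3cc(O)c(Oc4c(Oc5cc(O)c(O)c(Oc6cc(O)c(O)c(O)c6Oc6cc(O)c(O)c(O)c6)c5)cc(O)c(O)c4O)c(O)c3)c(O)c2)c(O)c1 | target

## Step count and least certain steps

Total step count: 24. Longest linear sequence: 15 steps (1 to 5, 12 to 14, 16 to 18, 21 to 24).

**Step 12 (key step).** The likeliest failure is loss of the vinylketene to dimerisation or to acylation of the product phenol. The terminal aryloxyacetylene may also oligomerise thermally before the cyclobutenone opens, because the capture is bimolecular and an aryl ynol ether is a weaker nucleophile than an alkyl one. The fallback sets out from 9 and 22 and returns at 27. The acetylide 11 raised from 9 is quenched with Me3SiCl instead of methanol to give {[2,6-dimethoxy-4-(2,4,6-trimethoxyphenoxy)phenoxy]ethynyl}trimethylsilane F1, a carbon-capped ynol ether that can be stored, used in excess and heated harder. Benzannulation with 22 would then give 4-[4-(benzyloxy)-3,5-dimethoxyphenoxy]-5-[2,6-dimethoxy-4-(2,4,6-trimethoxyphenoxy)phenoxy]-2,3-dimethoxy-6-(trimethylsilyl)phenol F2; the silicon stabilises the developing positive charge on the oxygen-bearing alkyne carbon. Protodesilylation of the electron-rich arylsilane with TBAF in THF would return 27.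

**Step 10.** The likeliest failure is poor regioselectivity of hydride delivery, since the electronic bias between aryloxy and methoxy is modest; displacement of aryloxide by addition–elimination is a second risk. The fallback sets out from 18 and 16 and returns at 22, removing the choice by symmetry. Compound 18 with two equivalents of 16 (i-Pr2NEt) gives 3,4-bis[4-(benzyloxy)-3,5-dimethoxyphenoxy]cyclobut-3-ene-1,2-dione F3, whose carbonyls are equivalent. LiAlH(OtBu)3 gives racemic 2,3-bis[4-(benzyloxy)-3,5-dimethoxyphenoxy]-4-hydroxycyclobut-2-en-1-one F4, and Ag2O with MeI gives racemic 2,3-bis[4-(benzyloxy)-3,5-dimethoxyphenoxy]-4-methoxycyclobut-2-en-1-one F5. Methanol with Et3N at 0 °C then exchanges only the aryloxy group on C3, the vinylogous aryl ester position, for methoxy. This exchange is downhill and leaves the C2 aryloxy group untouched, so it gives 22 and one recoverable equivalent of 16.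

**Step 16.** The likeliest failure is electron transfer from the very electron-rich phenoxide to the quinone, leading to oxidative coupling of the phenol; addition at the unsubstituted quinone carbon may also compete. The fallback sets out from 29 and 37 and returns at 43. Copper-mediated coupling under the conditions of step 19, with the ortho formyl group assisting, gives 3,4,5-trimethoxy-2-(ABCD–O)benzaldehyde F6. Baeyer–Villiger oxidation gives 3,4,5-trimethoxy-2-(ABCD–O)phenyl formate F7, and methanolysis gives 3,4,5-trimethoxy-2-(ABCD–O)phenol F8. F8 with Cs2CO3 and 41 in DMF then gives 43, which makes steps 17 and 18 unnecessary.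

**Step 19.** The likeliest failure is slow reaction at the doubly ortho-substituted, electron-rich bromide, so that protodebromination and degradation of the aldehyde compete. The fallback sets out from 36 and 31 and returns at 44, repeating the quinone logic of steps 16 to 18 on the small phenol. 36 and 31 (K2CO3, MeCN) give 3,5-dimethoxy-2-(3,4,5-trimethoxyphenoxy)cyclohexa-2,5-diene-1,4-dione F9. Dithionite gives 3,5-dimethoxy-2-(3,4,5-trimethoxyphenoxy)benzene-1,4-diol F10, which is silylated at its less hindered hydroxyl to 2,6-dimethoxy-3-(3,4,5-trimethoxyphenoxy)-4-[(triisopropylsilyl)oxy]phenol F11. Methylation gives triisopropyl[3,4,5-trimethoxy-2-(3,4,5-trimethoxyphenoxy)phenoxy]silane F12. CsF in DMF with 43 releases caesium 3,4,5-trimethoxy-2-(3,4,5-trimethoxyphenoxy)phenoxide F13, which should substitute the ortho fluorine and give 44.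

**Step 24.** The likeliest failure is incomplete ether cleavage, because partly demethylated aryloxyboron species precipitate from CH2Cl2; oxidative degradation of the free polyphenol during isolation is the second risk. The fallback sets out from 46 and returns at 47. The crude demethylation product is not isolated but acetylated at once (Ac2O, pyridine) to the henicosaacetate of 47 F14. This is stable to air and silica, so it can be purified and under-cleaved material removed. Degassed methanolysis with catalytic NaOMe under argon, followed by acidification, then releases 47.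

## Further compounds

F1 | step 12 | {[2,6-dimethoxy-4-(2,4,6-trimethoxyphenoxy)phenoxy]ethynyl}trimethylsilane | C[Si](C)(C)C#COc1c(OC)cc(Oc2c(OC)cc(OC)cc2OC)cc1OC
F2 | step 12 | 4-[4-(benzyloxy)-3,5-dimethoxyphenoxy]-5-[2,6-dimethoxy-4-(2,4,6-trimethoxyphenoxy)phenoxy]-2,3-dimethoxy-6-(trimethylsilyl)phenol | Oc1c([Si](C)(C)C)c(Oc2c(OC)cc(Oc3c(OC)cc(OC)cc3OC)cc2OC)c(Oc2cc(OC)c(OCc3ccccc3)c(OC)c2)c(OC)c1OC
F3 | step 10 | 3,4-bis[4-(benzyloxy)-3,5-dimethoxyphenoxy]cyclobut-3-ene-1,2-dione | O=C1C(=O)C(Oc2cc(OC)c(OCc3ccccc3)c(OC)c2)=C1Oc1cc(OC)c(OCc2ccccc2)c(OC)c1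
F4 | step 10 | racemic 2,3-bis[4-(benzyloxy)-3,5-dimethoxyphenoxy]-4-hydroxycyclobut-2-en-1-one | O=C1C(Oc2cc(OC)c(OCc3ccccc3)c(OC)c2)=C(Oc2cc(OC)c(OCc3ccccc3)c(OC)c2)C1O
F5 | step 10 | racemic 2,3-bis[4-(benzyloxy)-3,5-dimethoxyphenoxy]-4-methoxycyclobut-2-en-1-one | O=C1C(Oc2cc(OC)c(OCc3ccccc3)c(OC)c2)=C(Oc2cc(OC)c(OCc3ccccc3)c(OC)c2)C1OC
F6 | step 16 | 3,4,5-trimethoxy-2-(ABCD–O)benzaldehyde | O=Cc1cc(OC)c(OC)c(OC)c1Oc1c(OC)cc(Oc2c(Oc3c(OC)cc(Oc4c(OC)cc(OC)cc4OC)cc3OC)cc(OC)c(OC)c2OC)cc1OC
F7 | step 16 | 3,4,5-trimethoxy-2-(ABCD–O)phenyl formate | O=COc1cc(OC)c(OC)c(OC)c1Oc1c(OC)cc(Oc2c(Oc3c(OC)cc(Oc4c(OC)cc(OC)cc4OC)cc3OC)cc(OC)c(OC)c2OC)cc1OC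
F8 | step 16 | 3,4,5-trimethoxy-2-(ABCD–O)phenol | Oc1cc(OC)c(OC)c(OC)c1Oc1c(OC)cc(Oc2c(Oc3c(OC)cc(Oc4c(OC)cc(OC)cc4OC)cc3OC)cc(OC)c(OC)c2OC)cc1OC
F9 | step 19 | 3,5-dimethoxy-2-(3,4,5-trimethoxyphenoxy)cyclohexa-2,5-diene-1,4-dione | O=C1C=C(OC)C(=O)C(OC)=C1Oc1cc(OC)c(OC)c(OC)c1
F10 | step 19 | 3,5-dimethoxy-2-(3,4,5-trimethoxyphenoxy)benzene-1,4-diol | Oc1cc(OC)c(O)c(OC)c1Oc1cc(OC)c(OC)c(OC)c1
F11 | step 19 | 2,6-dimethoxy-3-(3,4,5-trimethoxyphenoxy)-4-[(triisopropylsilyl)oxy]phenol | CC(C)[Si](C(C)C)(C(C)C)Oc1cc(OC)c(O)c(OC)c1Oc1cc(OC)c(OC)c(OC)c1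
F12 | step 19 | triisopropyl[3,4,5-trimethoxy-2-(3,4,5-trimethoxyphenoxy)phenoxy]silane | CC(C)[Si](C(C)C)(C(C)C)Oc1cc(OC)c(OC)c(OC)c1Oc1cc(OC)c(OC)c(OC)c1
F13 | step 19 | caesium 3,4,5-trimethoxy-2-(3,4,5-trimethoxyphenoxy)phenoxide | [Cs+].[O-]c1cc(OC)c(OC)c(OC)c1Oc1cc(OC)c(OC)c(OC)c1
F14 | step 24 | henicosaacetate of 47 (every hydroxyl of 47 as acetate) | CC(=O)Oc1cc(OC(C)=O)c(Oc2cc(OC(C)=O)c(Oc3cc(OC(C)=O)c(OC(C)=O)c(OC(C)=O)c3Oc3cc(OC(C)=O)c(Oc4c(Oc5cc(OC(C)=O)c(OC(C)=O)c(Oc6cc(OC(C)=O)c(OC(C)=O)c(OC(C)=O)c6Oc6cc(OC(C)=O)c(OC(C)=O)c(OC(C)=O)c6)c5)cc(OC(C)=O)c(OC(C)=O)c4OC(C)=O)c(OC(C)=O)c3)c(OC(C)=O)c2)c(OC(C)=O)c1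
A1 | alternative 1 | 2,4,6-trifluorobenzaldehyde | O=Cc1c(F)cc(F)cc1F
A2 | alternative 1 | 2-fluoro-4-[2-(ABCD–O)-3,4,5-trimethoxyphenoxy]-6-[3,4,5-trimethoxy-2-(3,4,5-trimethoxyphenoxy)phenoxy]benzaldehyde | O=Cc1c(F)cc(Oc2cc(OC)c(OC)c(OC)c2Oc2c(OC)cc(Oc3c(Oc4c(OC)cc(Oc5c(OC)cc(OC)cc5OC)cc4OC)cc(OC)c(OC)c3OC)cc2OC)cc1Oc1cc(OC)c(OC)c(OC)c1Oc1cc(OC)c(OC)c(OC)c1
A3 | alternative 2 | 1,4-dimethoxy-1,3-bis(trimethylsilyloxy)buta-1,3-diene (mixture of double-bond isomers) | COC=C(O[Si](C)(C)C)C=C(OC)O[Si](C)(C)C
A4 | alternative 2 | 2-{6-[2,6-dimethoxy-4-(2,4,6-trimethoxyphenoxy)phenoxy]-2,3,4-trimethoxyphenoxy}propanedial | O=CC(C=O)Oc1c(Oc2c(OC)cc(Oc3c(OC)cc(OC)cc3OC)cc2OC)cc(OC)c(OC)c1OC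
A5 | alternative 2 | methyl 2-hydroxy-3-methoxy-5-{6-[2,6-dimethoxy-4-(2,4,6-trimethoxyphenoxy)phenoxy]-2,3,4-trimethoxyphenoxy}benzoate | COC(=O)c1cc(Oc2c(Oc3c(OC)cc(Oc4c(OC)cc(OC)cc4OC)cc3OC)cc(OC)c(OC)c2OC)cc(OC)c1O
A6 | alternative 3 | racemic 3,4-dimethoxy-4-(1-methoxyethenyl)-2-(3,4,5-trimethoxyphenoxy)cyclobut-2-en-1-one | O=C1C(Oc2cc(OC)c(OC)c(OC)c2)=C(OC)C1(OC)C(OC)=C
A7 | alternative 3 | 3,4,5-trimethoxy-2-(3,4,5-trimethoxyphenoxy)phenol | Oc1cc(OC)c(OC)c(OC)c1Oc1cc(OC)c(OC)c(OC)c1
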